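**Retrosynthetic overview**
1. Target 24 comes from 23 by hydrogenolysis of an O5 benzyl ether; O5 is freed last and under neutral conditions.
2. 23 comes from 15 and 18: ring B is built last by vinylketene/ynol ether benzannulation, forming C1'–C2' and C5'–C6'. The feature used is that C1' of ring B (bonded to C2 of ring C) lies between C2'–OH and C6'–OMe while C3', C4' and C5' carry only hydrogen.
3. 15 comes from 9 and 12: the C2–C(sp) bond and the (2S) centre are made by copper-catalysed enantioselective alkynylation of the 4-silyloxybenzopyrylium ion of chromone 9 with methoxyethyne.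
4. 9 comes from 1: ring A is bought, a phenol oxygen and an acetyl group are added, ring C is closed as the chromone, and the peri C5 methyl ether is exchanged for benzyl while the molecule is still achiral.
5. Ring order: A (bought), C (step 3), B (step 10).

Key step: step 10

Assumption: the StackPhos enantiomer used is the one that delivers the copper acetylide to the C2 face giving (2S); the CIP order O1 > alkynyl C > C3 > H is the same as for other 1-alkynes, so the facial sense carries over. Methoxyethyne and cyclobut-2-enone are made (steps 6, 8, 9), not bought.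

**Route**

Step 1
Reactants: 1 1,2,3,4-tetramethoxybenzene
Product: 4 2,3,4,5-tetramethoxyphenol, via aryllithium 2 (not isolated), via dimethyl arylboronate 3 (not isolated)
Conditions: n-BuLi, TMEDA, THF, 0 °C; B(OMe)3, −78 °C to rt; AcOH, 30% H2O2, 0 °C to rt
Reagents that add atoms: hydrogen peroxide, OO
Why: Directed ortho-lithiation beside a methoxy group (the two ring C–H positions are equivalent), borylation and boronate oxidation (aryl shift from boron to oxygen) should place the phenol oxygen on the former C5.

Step 2
Reactants: 4 2,3,4,5-tetramethoxyphenol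
Product: 5 1-(2-hydroxy-3,4,5,6-tetramethoxyphenyl)ethan-1-one
Conditions: AcOH, BF3·OEt2, 90 °C; then H2O
Reagents that add atoms: acetic acid, CC(=O)O
Why: BF3-promoted Friedel–Crafts C-acylation (Fries type, via the aryl acetate) can occur only at the single free ring position, which is ortho to the hydroxyl, and is driven by boron chelation of the resulting ortho-hydroxyaryl ketone.

Step 3
Reactants: 5 1-(2-hydroxy-3,4,5,6-tetramethoxyphenyl)ethan-1-one
Product: 7 5,6,7,8-tetramethoxy-4H-chromen-4-one, via enaminone 6 (not isolated)
Conditions: Me2NCH(OMe)2, toluene, 100 °C; then conc. HCl, CH2Cl2, 40 °C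
Reagents that add atoms: N,N-dimethylformamide dimethyl acetal, COC(OC)N(C)C
Why: Condensation of the methyl ketone with the amide acetal gives the enaminone, and acid then promotes conjugate addition of the phenol oxygen with loss of dimethylamine (6-endo addition–elimination), the standard chromone synthesis that closes ring C.

Step 4
Reactants: 7 5,6,7,8-tetramethoxy-4H-chromen-4-one
Product: 8 5-hydroxy-6,7,8-trimethoxy-4H-chromen-4-one
Conditions: BCl3 (1.5 equiv), CH2Cl2, −78 to 0 °C; then H2O
Reagents that add atoms: none
Why: BCl3 bound to the C4 carbonyl cleaves only the peri C5 methyl ether through a six-membered boron chelate (chelation-controlled demethylation), and it is used on the achiral chromone so that no Lewis acid has to act later on the C2–O1 bond, which in 23 and 24 is an ortho-oxygenated benzylic aryl ether.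

Step 5
Reactants: 8 5-hydroxy-6,7,8-trimethoxy-4H-chromen-4-one
Product: 9 5-(benzyloxy)-6,7,8-trimethoxy-4H-chromen-4-one
Conditions: BnBr, K2CO3, DMF, 60 °C
Reagents that add atoms: benzyl bromide, BrCc1ccccc1
Why: Williamson etherification of the C5 phenol gives a benzyl ether that is inert to silyl triflate, amine base, ketenes and heat and can be removed at the end under neutral conditions.

Step 6
Reactants: 10 chloroacetaldehyde dimethyl acetal
Product: 12 methoxyethyne, via sodium methoxyacetylide 11 (not isolated)
Conditions: NaNH2 (3 equiv), liquid NH3, −33 °C; cold saturated aq. NaCl, −70 °C; distilled into toluene at −78 °C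
Reagents that add atoms: none
Why: Threefold action of NaNH2 (elimination of methanol, elimination of HCl, then deprotonation of the alkyne) gives the sodium acetylide, which a cold aqueous quench converts into the volatile alkyne; this is the established preparation of methoxyethyne.

Step 7
Reactants: 9 5-(benzyloxy)-6,7,8-trimethoxy-4H-chromen-4-one; 12 methoxyethyne
Product: 15 (S)-5-(benzyloxy)-6,7,8-trimethoxy-2-(methoxyethynyl)chroman-4-one, via silyloxybenzopyrylium triflate 13 (not isolated), via silyl enol ether 14 (not isolated)
Conditions: Me3SiOTf (1.05 equiv), CH2Cl2, 23 °C; then CuI (10 mol%), StackPhos (12 mol%), i-Pr2NEt (1.6 equiv), 12 (2 equiv, toluene), −78 to −40 °C; then MeOH, KF (0.2 equiv), −40 to 0 °C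
Reagents that add atoms: none
Why: This is the copper-catalysed enantioselective alkynylation of a chromone through its 4-silyloxybenzopyrylium ion: the copper acetylide formed from 12 with CuI and amine adds to one face of C2 inside the chiral pocket of the P,N-ligand, which sets (2S), the amine is kept in excess over the silyl triflate so that the ynol ether never meets free acid, and the trimethylsilyl enol ether is unmasked by fluoride-catalysed methanolysis, which needs neither acid nor a stoichiometric enolate.

Step 8
Reactants: 16 3-oxocyclobutane-1-carboxylic acid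
Product: 17 3-bromocyclobutan-1-one
Conditions: HgO, Br2, MgSO4, CH2Cl2, 40 °C
Reagents that add atoms: bromine, BrBr
Why: The Cristol–Firth variant of the Hunsdiecker bromodecarboxylation (acyl hypobromite, loss of CO2, bromine capture by the cyclobutyl radical) should replace the carboxyl group by bromine without touching the ketone.

Step 9
Reactants: 17 3-bromocyclobutan-1-one
Product: 18 cyclobut-2-en-1-one
Conditions: n-Bu3N, 23 °C, product distilled under reduced pressure into a trap at −78 °C
Reagents that add atoms: none
Why: E1cB dehydrobromination of the β-bromo ketone by the tertiary amine gives the enone, which is distilled out of the high-boiling amine as it forms and is kept cold in solution.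

Step 10
Reactants: 15 (S)-5-(benzyloxy)-6,7,8-trimethoxy-2-(methoxyethynyl)chroman-4-one; 18 cyclobut-2-en-1-one
Product: 23 (S)-5-(benzyloxy)-2-(2-hydroxy-6-methoxyphenyl)-6,7,8-trimethoxychroman-4-one, via vinylketene 19 (not isolated), via vinylcyclobutenone 20 (not isolated), via dienylketene 21 (not isolated), via cyclohexadienone 22 (not isolated)
Conditions: toluene (base-washed glassware), 80 °C, 18 (1.5 equiv) added over 6 h; then 100 °C, 2 h
Reagents that add atoms: none
Why: On warming, 18 opens by 4π electrocyclic cleavage to vinylketene 19, which adds to the ynol ether of 15 in a [2+2] cycloaddition (ketene carbonyl carbon to the alkyne carbon bearing C2, ketene α-carbon to the methoxy-bearing carbon); this forms C1'–C2' and C5'–C6' and gives 20, which opens again (4π) to dienylketene 21, closes to 22 and enolises to the phenol. The closest known reaction type is the Danheiser benzannulation of cyclobutenones with alkoxyalkynes to 2-substituted resorcinol monoethers; the parent cyclobutenone and an ynol ether with a propargylic aryloxy group are new partners for it. Ring B is closed by a thermal disrotatory 6π electrocyclisation of 21 (ketene carbon onto the terminal CH2, restoring the C2'–C3' bond), followed by tautomerisation to the arene. No stereocentre is created: the sp3 ring carbon of 20 is transient, and C2 should be carried through unchanged because the cascade is thermal and neutral and touches neither C2–H nor C3–H. The selectivity needed is the regiochemistry of the [2+2] step, secured by the methoxy group, which makes the alkyne carbon attached to C2 the nucleophilic terminus that attacks the ketene carbonyl carbon, so that C1' ends between the new hydroxyl (ketene oxygen) and the methoxyl. Chemoselectivity for the alkyne over the C4 ketone and the aryl ethers rests on the ynol ether being the only strongly nucleophilic π-bond in 15.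

Step 11
Reactants: 23 (S)-5-(benzyloxy)-2-(2-hydroxy-6-methoxyphenyl)-6,7,8-trimethoxychroman-4-one
Product: 24 (S)-5-hydroxy-2-(2-hydroxy-6-methoxyphenyl)-6,7,8-trimethoxychroman-4-one
Conditions: H2 (1 atm), Pd/C, EtOAc, 23 °C
Reagents that add atoms: none
Why: Heterogeneous palladium-catalysed hydrogenolysis of the O5 benzyl ether is neutral, so that the (2S) centre, which acid or base could scramble by opening ring C, should be kept.

**Compound list**
1 | 1,2,3,4-tetramethoxybenzene | COc1ccc(OC)c(OC)c1OC | starting material
2 | (2,3,4,5-tetramethoxyphenyl)lithium | [Li]c1cc(OC)c(OC)c(OC)c1OC | intermediate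
3 | dimethyl (2,3,4,5-tetramethoxyphenyl)boronate | COB(OC)c1cc(OC)c(OC)c(OC)c1OC | intermediate
4 | 2,3,4,5-tetramethoxyphenol | Oc1cc(OC)c(OC)c(OC)c1OC | intermediate
5 | 1-(2-hydroxy-3,4,5,6-tetramethoxyphenyl)ethan-1-one | CC(=O)c1c(O)c(OC)c(OC)c(OC)c1OC | intermediate
6 | (E)-3-(dimethylamino)-1-(2-hydroxy-3,4,5,6-tetramethoxyphenyl)prop-2-en-1-one | CN(C)/C=C/C(=O)c1c(O)c(OC)c(OC)c(OC)c1OC | intermediate
7 | 5,6,7,8-tetramethoxy-4H-chromen-4-one | O=c1ccoc2c(OC)c(OC)c(OC)c(OC)c12 | intermediate
8 | 5-hydroxy-6,7,8-trimethoxy-4H-chromen-4-one | O=c1ccoc2c(OC)c(OC)c(OC)c(O)c12 | intermediate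
9 | 5-(benzyloxy)-6,7,8-trimethoxy-4H-chromen-4-one | O=c1ccoc2c(OC)c(OC)c(OC)c(OCc3ccccc3)c12 | intermediate
10 | chloroacetaldehyde dimethyl acetal (2-chloro-1,1-dimethoxyethane) | COC(OC)CCl | starting material
11 | sodium methoxyacetylide | [Na+].[C-]#COC | intermediate
12 | methoxyethyne | C#COC | intermediate
13 | 5-(benzyloxy)-6,7,8-trimethoxy-4-(trimethylsilyloxy)chromenylium trifluoromethanesulfonate | C[Si](C)(C)Oc1cc[o+]c2c(OC)c(OC)c(OC)c(OCc3ccccc3)c12.[O-]S(=O)(=O)C(F)(F)F | intermediate
14 | (S)-5-(benzyloxy)-6,7,8-trimethoxy-2-(methoxyethynyl)-4-(trimethylsilyloxy)-2H-chromene | COC#C[C@@H]1C=C(O[Si](C)(C)C)c2c(OCc3ccccc3)c(OC)c(OC)c(OC)c2O1 | intermediate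
15 | (S)-5-(benzyloxy)-6,7,8-trimethoxy-2-(methoxyethynyl)chroman-4-one | COC#C[C@@H]1CC(=O)c2c(OCc3ccccc3)c(OC)c(OC)c(OC)c2O1 | intermediate
16 | 3-oxocyclobutane-1-carboxylic acid | O=C1CC(C(=O)O)C1 | starting material
17 | 3-bromocyclobutan-1-one | O=C1CC(Br)C1 | intermediate
18 | cyclobut-2-en-1-one | O=C1C=CC1 | intermediate
19 | buta-1,3-dien-1-one (vinylketene) | C=CC=C=O | intermediate
20 | (S)-5-(benzyloxy)-6,7,8-trimethoxy-2-(2-methoxy-4-oxo-3-vinylcyclobut-1-en-1-yl)chroman-4-one, both epimers at the sp3 carbon of the four-membered ring | COC1=C([C@@H]2CC(=O)c3c(OCc4ccccc4)c(OC)c(OC)c(OC)c3O2)C(=O)C1C=C | intermediate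
21 | (S)-5-(benzyloxy)-6,7,8-trimethoxy-2-[(3E)-3-methoxy-1-oxohexa-1,3,5-trien-2-yl]chroman-4-one | C=C/C=C(/OC)C(=C=O)[C@@H]1CC(=O)c2c(OCc3ccccc3)c(OC)c(OC)c(OC)c2O1 | intermediate
22 | (S)-5-(benzyloxy)-6,7,8-trimethoxy-2-(2-methoxy-6-oxocyclohexa-1,3-dien-1-yl)chroman-4-one | COC1=C([C@@H]2CC(=O)c3c(OCc4ccccc4)c(OC)c(OC)c(OC)c3O2)C(=O)CC=C1 | intermediate
23 | (S)-5-(benzyloxy)-2-(2-hydroxy-6-methoxyphenyl)-6,7,8-trimethoxychroman-4-one | COc1cccc(O)c1[C@@H]1CC(=O)c2c(OCc3ccccc3)c(OC)c(OC)c(OC)c2O1 | intermediate
24 | (S)-5-hydroxy-2-(2-hydroxy-6-methoxyphenyl)-6,7,8-trimethoxychroman-4-one | COc1cccc(O)c1[C@@H]1CC(=O)c2c(O)c(OC)c(OC)c(OC)c2O1 | target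

**Step count**
Total: 11 steps. Longest linear sequence: 8 steps (1, 2, 3, 4, 5, 7, 10, 11).

**Steps most likely to fail**

Step 7. What may go wrong: the free ynol ether may be attacked through its nucleophilic β-carbon by the benzopyrylium ion or by residual silyl triflate before it is turned into the copper acetylide, giving unselective addition and loss of the alkyne. The unmasking of the enol ether may also open ring C by β-elimination and erode the C2 configuration. Fallback, setting out from 9 and 12 and coming back at 15: the alkynyl group is delivered as a preformed zinc acetylide and the enantiomers are separated. 12 is deprotonated with n-BuLi in THF at −78 °C to give lithium methoxyacetylide F1. ZnCl2 then converts F1 into (methoxyethynyl)zinc chloride F2. F2 is added at −78 °C to pyrylium triflate 13, prepared from 9 as in step 7, so that no neutral ynol ether is present. This should give racemic 5-(benzyloxy)-6,7,8-trimethoxy-2-(methoxyethynyl)-4-(trimethylsilyloxy)-2H-chromene F3. Fluoride-catalysed methanolysis of F3 as in step 7 should give racemic 5-(benzyloxy)-6,7,8-trimethoxy-2-(methoxyethynyl)chroman-4-one F4. Preparative chromatography on a chiral stationary phase separates F4 into 15 and (R)-5-(benzyloxy)-6,7,8-trimethoxy-2-(methoxyethynyl)chroman-4-one F5. F5 is set aside and 15 is carried on to step 10.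

Step 10. What may go wrong: cyclobutenone may be consumed by oligomerisation or by cycloaddition with its own vinylketene faster than the hindered internal alkyne captures the ketene; a second vinylketene may acylate the newly formed phenol; prolonged heating may ionise the propargylic C2–O1 bond of the ynol ether. Fallback, setting out from 15 and coming back at 23 by way of 20: vinylketene 19 is generated without heat by 1,4-dehydrochlorination. (E)-But-2-enoyl chloride (1.5 equiv) is added slowly to 15 and i-Pr2NEt (1.6 equiv) in toluene at 0 to 23 °C, so that the [2+2] adduct 20 forms cold and before any phenol exists. The ammonium salt is filtered off and the solution is passed through a short pad of basic alumina to remove base. The solution is then warmed to 80 °C to take 20 through 21 and 22 to 23. This fallback makes no compound outside the compound list; its line in the block below is F0.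

Step 11. What may go wrong: reductive cleavage of the benzylic C2–O1 bond of ring C (opening to the dihydrochalcone) may compete with debenzylation at the hindered peri oxygen. Fallback, setting out from 23 and coming back at 24: non-reductive debenzylation with BCl3 (2.2 equiv) and pentamethylbenzene (3 equiv) as cation scavenger in CH2Cl2 at −78 °C, quenched cold with water. A benzyl ether peri to the carbonyl should cleave within minutes at this temperature, far below what a methyl ether would need, so the C2–O1 bond is exposed to the Lewis acid only briefly. This fallback makes no compound outside the compound list; its line in the block below is F0.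

**Further compounds**
F1 | step 7 | lithium methoxyacetylide | [Li]C#COC
F2 | step 7 | (methoxyethynyl)zinc chloride | COC#C[Zn]Cl
F3 | step 7 | racemic 5-(benzyloxy)-6,7,8-trimethoxy-2-(methoxyethynyl)-4-(trimethylsilyloxy)-2H-chromene | COC#CC1C=C(O[Si](C)(C)C)c2c(OCc3ccccc3)c(OC)c(OC)c(OC)c2O1
F4 | step 7 | racemic 5-(benzyloxy)-6,7,8-trimethoxy-2-(methoxyethynyl)chroman-4-one | COC#CC1CC(=O)c2c(OCc3ccccc3)c(OC)c(OC)c(OC)c2O1
F5 | step 7 | (R)-5-(benzyloxy)-6,7,8-trimethoxy-2-(methoxyethynyl)chroman-4-one | COC#C[C@H]1CC(=O)c2c(OCc3ccccc3)c(OC)c(OC)c(OC)c2O1
F0 | step 10 | none | none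
F0 | step 11 | none | none
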